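## Retrosynthetic overview

1. Niveusin B (25) comes from 15-O-TBS niveusin B (24) by desilylation. Compound 24 forms in one photocatalytic step: an intramolecular decatungstate/CrCl2 allylic C–H allylation of a Z-enal, masked as a spiro-lactol, that forms C6–C7 and the 10-membered ring. The C8-oxygen lactonises onto the methyl ester in the same step.
2. The spiro-lactol (23), with its Z-C4=C5 bond, C3 hemiketal oxygen and THF ring, comes from furan photo-oxygenation (1O2, then Me2S) of a 2-alkyl-3-(silyloxymethyl)furan (21). The pendant tertiary C10-OH traps the endoperoxide.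
3. The C8 angelate and the 2-alkylacrylate (C7, C11–C13) come from the epoxide (14) derived from (R)-3-hydroxybutyrolactone. The epoxide is opened with acetylide and the alkyne is converted by Pd-catalysed Markovnikov hydroesterification. C10 is set by chelation-controlled addition of a furylethyl Grignard (9) to the β-hydroxy methyl ketone from the lactone.
4. Stereochemistry: C8 comes from the lactone, C10 from 1,3-induction from C8, C7/C6 from the macrocyclic chair transition state (trans-lactone), and C3 from the bridged hemiketal.
5. Ring order: the THF/spiro rings form first (photo-oxygenation). The 10-membered carbocycle and the lactone then form together in the key step.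

Assumptions: (R)-3-hydroxy-γ-butyrolactone (from D-malic acid) is a commercial chiral building block. C2-lithiation of 3 is taken as the major pathway, with any C5 isomer removed by chromatography. The C3 hemiketal configuration is fixed by the cis-bridged oxabicycle, because the ring-opened hemiketal equilibrates through the C3 ketone.

## Route

**Step 1**
Reactants: 1 furan-3-ylmethanol; 2 tert-butyldimethylsilyl chloride (TBSCl)
Product: 3 tert-butyldimethyl(furan-3-ylmethoxy)silane
Conditions: imidazole, DMF, 25 °C
Reagents that add atoms: 2, TBSCl, CC(C)(C)[Si](C)(C)Cl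
Why: Standard silylation of the primary alcohol; no stereocentre is involved.

**Step 2**
Reactants: 3; 4 ethylene oxide
Product: 5 2-[3-(TBSoxymethyl)furan-2-yl]ethan-1-ol
Conditions: n-BuLi, THF, –78→0 °C; then 4, BF3·OEt2, –78 °C
Reagents that add atoms: 4, ethylene oxide, C1CO1
Why: α-Lithiation of the furan at C2 followed by BF3-promoted epoxide opening installs the C2–C1 two-carbon chain.

**Step 3**
Reactants: 5; 6 carbon tetrabromide
Product: 7 2-(2-bromoethyl)-3-(TBSoxymethyl)furan
Conditions: PPh3, CH2Cl2, 0 °C
Reagents that add atoms: 6, CBr4, BrC(Br)(Br)Br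
Why: Appel bromination converts the primary alcohol to the bromide under neutral conditions that the furan tolerates.

**Step 4**
Reactants: 7; 8 magnesium turnings
Product: 9 2-[3-(TBSoxymethyl)furan-2-yl]ethylmagnesium bromide
Conditions: Mg, I2 (cat.), THF, 25 °C
Reagents that add atoms: 8, magnesium, [Mg]
Why: Oxidative insertion of Mg into the primary C–Br bond (Grignard formation) gives the C1 nucleophile; the furan and the silyl ether are inert to Mg.

**Step 5**
Reactants: 10 (R)-3-hydroxy-γ-butyrolactone [(4R)-4-hydroxydihydrofuran-2(3H)-one]; 11 methylmagnesium bromide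
Product: 12 (4R)-2-methyltetrahydrofuran-2,4-diol (C2 anomers)
Conditions: 11 (2.2 equiv), THF, –78 °C, quench cold (sat. NH4Cl)
Reagents that add atoms: 11, MeMgBr, C[Mg]Br
Why: The first equivalent deprotonates the OH and the second adds once to the lactone to give a stable magnesium hemiketalate, so there is no over-addition at –78 °C, and the C8 (R) carbinol is untouched.

**Step 6**
Reactants: 12 lactol; 9 Grignard reagent
Product: 13 (2R,4S)-6-[3-(TBSoxymethyl)furan-2-yl]-4-methylhexane-1,2,4-triol
Conditions: 9 (3.5 equiv), THF, –78→0 °C
Reagents that add atoms: none (9 is listed as a reactant)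
Why: The lactol opens to the methyl ketone, whose C8 alkoxide chelates Mg in a six-membered chair with the C7 chain equatorial, so axial delivery of the furylethyl group to C10 gives the 1,3-anti diol (C10 = S) by chelation-controlled 1,3-induction; this is a Grignard addition to a ketone.

**Step 7**
Reactants: 13
Product: 14 (2S)-4-[3-(TBSoxymethyl)furan-2-yl]-2-methyl-1-[(2R)-oxiran-2-yl]butan-2-ol
Conditions: TsCl (1.05 equiv), Et3N, Me3N·HCl (cat.), CH2Cl2, 0 °C; then K2CO3, MeOH, 25 °C
Reagents that add atoms: none
Why: Selective tosylation of the primary alcohol, then 3-exo-tet closure by the secondary C8 alkoxide (Payne-type epoxide formation); the C8–O bond is never broken, so C8 is retained.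

**Step 8**
Reactants: 14; 15 lithium acetylide–ethylenediamine complex
Product: 16 (4S,6S)-8-[3-(TBSoxymethyl)furan-2-yl]-6-methyloct-1-yne-4,6-diol
Conditions: 15 (3 equiv), DMSO, 25 °C
Reagents that add atoms: 15, LiC≡CH·H2NCH2CH2NH2, [Li]C#C
Why: SN2 opening at the unhindered terminal epoxide carbon (C7) forms the C7–C11 bond, and C8 keeps its configuration because its C–O bond is not broken.

**Step 9**
Reactants: 16; 17 angelic acid [(2Z)-2-methylbut-2-enoic acid]
Product: 18 C8 angelate of 16 [(4S,6S)-6-hydroxy-6-methyl-8-(furyl)oct-1-yn-4-yl (2Z)-2-methylbut-2-enoate]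
Conditions: 17, 2,4,6-Cl3C6H2COCl, Et3N, THF, 25 °C; then 16, DMAP, toluene, 25 °C
Reagents that add atoms: 17, angelic acid, C/C=C(/C)C(=O)O (listed as a reactant)
Why: Yamaguchi esterification of the mixed anhydride acylates the secondary C8-OH selectively over the tertiary C10-OH and keeps the Z-olefin; the angelate also stops C8-O from forming the wrong lactone later.

**Step 10**
Reactants: 18; 19 carbon monoxide; 20 methanol
Product: 21 methyl (4S,6S)-6-hydroxy-6-methyl-2-methylidene-4-[(2Z)-2-methylbut-2-enoyloxy]-8-[3-(TBSoxymethyl)furan-2-yl]octanoate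
Conditions: Pd(OAc)2 (2 mol%), 2-pyridyl-di-tert-butylphosphine (8 mol%), MsOH (5 mol%), CO (10 bar), MeOH, 50 °C
Reagents that add atoms: 19, CO, [C-]#[O+]; 20, MeOH, CO
Why: Pd–H Markovnikov hydroesterification (the Alpha-process type of catalyst) converts the terminal alkyne into the branched 2-alkylacrylate, which supplies C11–C13 and the C7 allylic CH2, while the angelate and furan are untouched.

**Step 11**
Reactants: 21; 22 oxygen
Product: 23 (7S)-2-hydroxy-4-[(TBSoxy)methyl]-7-methyl-7-{(2S)-2-[(2Z)-2-methylbut-2-enoyloxy]-4-(methoxycarbonyl)pent-4-en-1-yl}-1,6-dioxaspiro[4.4]non-3-ene (spiro C5 and lactol C2 as epimeric mixtures)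
Conditions: tetraphenylporphyrin (1 mol%), O2, white LEDs, CH2Cl2, –78 °C; then Me2S (5 equiv), –78→0 °C
Reagents that add atoms: 22, O2, O=O
Why: Singlet-oxygen [4+2] cycloaddition to the furan is followed by opening of the endoperoxide at the more substituted furan carbon by the pendant C10-OH (intramolecular spiroketalisation, no new stereocentre fixed) and Me2S reduction of the hydroperoxide, and the Z-C4=C5 bond is held in the dihydrofuran ring.

**Step 12**
Reactants: 23
Product: 24 15-O-TBS niveusin B
Conditions: CrCl2 (20 mol%), 4,4′-di-tert-butylbipyridine (20 mol%), tetrabutylammonium decatungstate (TBADT, 2 mol%), MeCN/THF (4:1), 2 mM, 390 nm LEDs, 25 °C, 24 h (slow addition of 23)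
Reagents that add atoms: none (MeOH is lost)
Why: Proposed new method: excited decatungstate abstracts an allylic C7–H of the 2-alkylacrylate, Cr(II) traps the delocalised allyl radical at the CH2 terminus as an allyl-Cr(III), the Cr(III) Lewis acid ionises the spiro-lactol to the Z-enal (C3 becomes the bridged hemiketal), and an anti chair Zimmerman–Traxler addition through C7 forms the C6–C7 bond and the ten-membered ring, after which the Cr alkoxide lactonises onto the methyl ester and reduced decatungstate reduces Cr(III) to Cr(II) while supplying the proton; the closest known reactions are photoredox/Cr allylic C–H allylation of aldehydes and the intramolecular NHK closure of 2-(bromomethyl)alk-2-enoates to α-methylene-γ-lactones, and the new element is HAT activation of an electron-poor 2-alkylacrylate for a macrocyclisation, with C7 set by 1,2-induction from C8 and C6 by the anti chair transition state to give the trans-fused lactone.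

**Step 13**
Reactants: 24
Product: 25 niveusin B
Conditions: HF·pyridine, THF/pyridine, 0 °C, 3 h
Reagents that add atoms: none
Why: Fluoride cleaves the primary TBS ether (silyl ether deprotection) under buffered conditions that leave the bridged hemiketal, the Z-angelate and the α-methylene lactone intact.

## Compound list
1 | furan-3-ylmethanol | OCc1ccoc1 | starting material
2 | tert-butyldimethylsilyl chloride | CC(C)(C)[Si](C)(C)Cl | starting material
3 | tert-butyldimethyl(furan-3-ylmethoxy)silane | CC(C)(C)[Si](C)(C)OCc1ccoc1 | intermediate
4 | ethylene oxide | C1CO1 | starting material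
5 | 2-[3-(TBSoxymethyl)furan-2-yl]ethanol | CC(C)(C)[Si](C)(C)OCc1ccoc1CCO | intermediate
6 | carbon tetrabromide | BrC(Br)(Br)Br | starting material
7 | 2-(2-bromoethyl)-3-(TBSoxymethyl)furan | CC(C)(C)[Si](C)(C)OCc1ccoc1CCBr | intermediate
8 | magnesium | [Mg] | starting material
9 | furylethylmagnesium bromide | CC(C)(C)[Si](C)(C)OCc1ccoc1CC[Mg]Br | intermediate
10 | (R)-3-hydroxy-γ-butyrolactone | O=C1C[C@@H](O)CO1 | starting material
11 | methylmagnesium bromide | C[Mg]Br | starting material
12 | (4R)-2-methyltetrahydrofuran-2,4-diol | CC1(O)C[C@@H](O)CO1 | intermediate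
13 | (2R,4S)-triol | CC(C)(C)[Si](C)(C)OCc1ccoc1CC[C@](C)(O)C[C@@H](O)CO | intermediate
14 | epoxy alcohol | CC(C)(C)[Si](C)(C)OCc1ccoc1CC[C@](C)(O)C[C@@H]1CO1 | intermediate
15 | lithium acetylide (EDA complex) | [Li]C#C | starting material
16 | alkyne diol | CC(C)(C)[Si](C)(C)OCc1ccoc1CC[C@](C)(O)C[C@@H](O)CC#C | intermediate
17 | angelic acid | C/C=C(/C)C(=O)O | starting material
18 | C8 angelate alkyne | CC(C)(C)[Si](C)(C)OCc1ccoc1CC[C@](C)(O)C[C@@H](OC(=O)/C(C)=C\C)CC#C | intermediate
19 | carbon monoxide | [C-]#[O+] | starting material
20 | methanol | CO | starting material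
21 | acrylate | CC(C)(C)[Si](C)(C)OCc1ccoc1CC[C@](C)(O)C[C@@H](OC(=O)/C(C)=C\C)CC(=C)C(=O)OC | intermediate
22 | oxygen | O=O | starting material
23 | spiro-lactol (C2, C5 unspecified) | OC1OC2(CC[C@@](C)(C[C@@H](OC(=O)/C(C)=C\C)CC(=C)C(=O)OC)O2)C(CO[Si](C)(C)C(C)(C)C)=C1 | intermediate
24 | 15-O-TBS niveusin B | C=C1C(=O)O[C@@H]2/C=C(/CO[Si](C)(C)C(C)(C)C)[C@@]3(O)CC[C@@](C)(C[C@@H](OC(=O)/C(C)=C\C)[C@@H]12)O3 | intermediate
25 | niveusin B | C=C1C(=O)O[C@@H]2/C=C(/CO)[C@@]3(O)CC[C@@](C)(C[C@@H](OC(=O)/C(C)=C\C)[C@@H]12)O3 | target

## Totals
Total steps: 13. Longest linear sequence: 12 (1→3→5→7→9→13→14→16→18→21→23→24→25; the lactone branch 10→12 joins at step 6).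

## Three steps most likely to fail
1. **Step 12 (new method).** Decatungstate may abstract the lactol C–H, the CH2OTBS C–H or the angelate allylic C–H instead of C7–H, because HAT from an electron-poor acrylate is polarity-mismatched. The 10-membered closure may also be slow, or the hydroxy ester may not lactonise spontaneously.
   Fallback (known chemistry, different approach): close the ring by the precedented intramolecular Cr(II) Nozaki–Hiyama–Kishi allylation of a preformed (E)-2-(bromomethyl)alk-2-enoate.
   - From triol 13: silylate the primary OH (TESCl), angeloylate C8 (Yamaguchi), remove the TES group, and oxidise (Dess–Martin) to the C7 aldehyde.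
   - Convert the aldehyde to the bromide by Baylis–Hillman with methyl acrylate (DABCO), then MsCl/Et3N followed by LiBr.
   - Photo-oxygenate as in step 11 with PPh3 as the reductant, so the allylic bromide is spared, and add CrCl2 (stoichiometric, THF, 0.5 mM).
2. **Step 6 (C10 diastereoselectivity).** Chelation control with a free alkoxide and a methyl ketone may give less than about 5:1 for the 1,3-anti diol.
   Fallback: change the stereocontrol element.
   - Convert lactone 10 to the acetonide-protected methyl ketone: Weinreb amide formation (MeNHOMe·HCl, AlMe3), acetonide formation (Me2C(OMe)2, CSA), then MeMgBr.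
   - Add the furylethyl nucleophile as its organotitanium reagent (9 + ClTi(OiPr)3) under Reetz-type chelation control, then remove the acetonide (AcOH/H2O) to give 13.
   - Separate any C10 epimer at the alkyne stage (16).
3. **Step 10 (Pd/CO/MsOH with a furan and a furfuryl silyl ether).** The acid may cleave the TBS ether or damage the furan.
   Fallback: open epoxide 14 with isopropenylMgBr/CuI instead of acetylide, angeloylate C8, then convert the isopropenyl group to the same acrylate by SeO2/TBHP allylic oxidation, MnO2, NaClO2 (Pinnick) and TMSCHN2.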